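**Assumptions:** The target has no stereocentres (isoirigenin = 5,7,3'-trihydroxy-8,4',5'-trimethoxyisoflavone), so nothing needs to be set or preserved stereochemically. Compounds 1, 2, 5, 7, 9 and 10 are taken as commercially available.

## Retrosynthesis
- The C3–C1' bond is made last by Suzuki coupling of 3-iodochromone **8** with aryl-Bpin **11**.
- Iodochromone **8** comes from the enaminone of 2,4,6-trihydroxy-3-methoxyacetophenone (**4**) by iodocyclisation, which forms the pyranone ring.
- Acetophenone **4** comes from Friedel–Crafts acetylation of 1,2,3,5-tetramethoxybenzene, which is mirror-symmetric so only one regioisomer forms, followed by ortho/para demethylation that spares the meta OMe.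
- Boronate **11** comes from sterically controlled Ir-catalysed C–H borylation of 2,3-dimethoxyphenol at C5, which carries the required 3'-OH/4'-OMe/5'-OMe pattern.
- No protecting groups are used.

## Forward route

**Step 1**
Reactants: 1 (1,2,3,5-tetramethoxybenzene); 2 (acetic anhydride)
Product: 3 (1-(2,3,4,6-tetramethoxyphenyl)ethanone)
Conditions: Ac2O, BF3·Et2O, CH2Cl2, 0 °C to rt
Reagents that add atoms: acetic anhydride, CC(=O)OC(C)=O
Why: Friedel–Crafts acylation. The two free positions of 1 are equivalent by symmetry, and the site between two OMe groups is the most activated. Any ortho-demethylated by-product converges in step 2.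

**Step 2**
Reactants: 3
Product: 4 (1-(2,4,6-trihydroxy-3-methoxyphenyl)ethanone)
Conditions: BCl3 (4 equiv), CH2Cl2, –78 °C to rt; MeOH quench
Reagents that add atoms: none
Why: Lewis-acid ether cleavage. The two ortho OMe groups (chelated by the carbonyl) and the para OMe (conjugated) are cleaved. The meta 3-OMe is neither chelated nor conjugated, so it survives.

**Step 3**
Reactants: 4; 5 (N,N-dimethylformamide dimethyl acetal)
Product: 6 ((E)-3-(dimethylamino)-1-(2,4,6-trihydroxy-3-methoxyphenyl)prop-2-en-1-one)
Conditions: DMF-DMA (2.5 equiv), toluene, 80 °C
Reagents that add atoms: DMF-DMA, CN(C)C(OC)OC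
Why: The acetyl methyl condenses with DMF-DMA (enaminone formation). The chelated phenols are poorly nucleophilic, so O-methylation is minor.

**Step 4**
Reactants: 6; 7 (iodine)
Product: 8 (5,7-dihydroxy-3-iodo-8-methoxychromen-4-one)
Conditions: I2 (1.1 equiv), CHCl3, rt
Reagents that add atoms: iodine, II
Why: Electrophilic iodination of the enaminone α-carbon is followed by 6-endo attack of the 2'-OH on the iminium and loss of HNMe2, closing the pyranone ring. The E-alkene geometry is lost here.

**Step 5**
Reactants: 9 (2,3-dimethoxyphenol); 10 (bis(pinacolato)diboron)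
Product: 11 (2,3-dimethoxy-5-(pinacolatoboryl)phenol)
Conditions: [Ir(cod)OMe]2 (1.5 mol%), dtbpy (3 mol%), B2pin2 (1.5 equiv), THF, 80 °C; aqueous work-up
Reagents that add atoms: B2pin2, CC1(C)OB(OC1(C)C)B1OC(C)(C)C(C)(C)O1
Why: Ir-catalysed C–H borylation is sterically controlled. C5 is the only position with two ortho H's, so it is borylated selectively. Any ArO–Bpin formed is hydrolysed on work-up.

**Step 6**
Reactants: 8; 11
Product: 12 (isoirigenin)
Conditions: Pd(PPh3)4 (5 mol%), K2CO3 (3 equiv), dioxane/H2O 4:1, 90 °C
Reagents that add atoms: none
Why: Suzuki–Miyaura coupling of the vinyl iodide C3–I with the aryl-Bpin forms the isoflavone C3–aryl bond. The free phenols are tolerated as phenoxides, and there are no stereocentres.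

## Checks performed
- Ring A: C5-OH, C7-OH, C8-OMe and C8a–O match the target.
- Ring B: 3'-OH flanked by 4',5'-OMe matches the target; borylation at C5 of 2,3-dimethoxyphenol gives attachment meta to both OH and OMe, with OMe at the central position.
- Atom balance holds at each step.
- Only ring A carries methyl ethers that are cleaved (step 2), and this happens before ring B is attached. The final product **12** is the target with no further manipulation.

## Compound list
1 | 1,2,3,5-tetramethoxybenzene | COc1cc(OC)cc(OC)c1OC | starting material
2 | acetic anhydride | CC(=O)OC(C)=O | starting material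
3 | 1-(2,3,4,6-tetramethoxyphenyl)ethanone | CC(=O)c1c(OC)cc(OC)c(OC)c1OC | intermediate
4 | 1-(2,4,6-trihydroxy-3-methoxyphenyl)ethanone | CC(=O)c1c(O)cc(O)c(OC)c1O | intermediate
5 | DMF dimethyl acetal | CN(C)C(OC)OC | starting material
6 | (E)-enaminone | CN(C)/C=C/C(=O)c1c(O)cc(O)c(OC)c1O | intermediate
7 | iodine | II | starting material
8 | 5,7-dihydroxy-3-iodo-8-methoxychromen-4-one | O=c1c(I)coc2c(OC)c(O)cc(O)c12 | intermediate
9 | 2,3-dimethoxyphenol | COc1cccc(O)c1OC | starting material
10 | bis(pinacolato)diboron | CC1(C)OB(OC1(C)C)B1OC(C)(C)C(C)(C)O1 | starting material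
11 | 2,3-dimethoxy-5-(Bpin)phenol | COc1cc(B2OC(C)(C)C(C)(C)O2)cc(O)c1OC | intermediate
12 | isoirigenin (achiral, no stereocentres) | COc1cc(-c2coc3c(OC)c(O)cc(O)c3c2=O)cc(O)c1OC | target

## Summary
- Total steps: 6.
- Longest linear sequence: 5 steps (1 → 3 → 4 → 6 → 8 → 12).

**Three steps most likely to fail, with fallbacks**
1. **Step 2 (selective demethylation, 3-OMe retained).** BCl3 could over-cleave the 3-OMe or give an incomplete reaction. Fallback: build the same acetophenone **4** from commercial 2,4,6-trihydroxyacetophenone by bis-benzylation, C3 formylation, Dakin oxidation, methylation and hydrogenolysis.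
2. **Step 4 (iodocyclisation on the free-phenol enaminone).** Competing ring iodination at C6 or N/O-methylation in step 3 is possible. Fallback: protect the phenols of **4** as bis-MOM ethers before the DMF-DMA step and remove them with HCl after the Suzuki coupling.
3. **Step 6 (Suzuki coupling with free phenols and an electron-rich aryl-Bpin).** Protodeboronation or a stalled oxidative addition onto the phenoxide is possible. Fallback: change the strategy to a deoxybenzoin route, in which the arylacetic acid from the B-ring aldehyde is acylated onto the A-ring arene and ring-closed with BF3/DMF/MeSO2Cl.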